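**Retrosynthetic overview**

- The strategy rests on the vicinal cis dioxygen pair C8 (tertiary OH) / C9 (OAc) inside the ten-membered ring C1–C10. Both carbons can be carbonyl carbons, so the ring is opened at C8–C9 to a C9 aldehyde / C8 ketone and closed by a samarium pinacol coupling.
- The γ-lactone (C7–O–C19–C17–C8) is made last, by oxidative lactonization of the C7/C19 diol. Ring order: ring A (from carvone), then the ten-membered ring (step 23), then the lactone (step 26).
- The seco chain is joined at C4–C5 by a B-alkyl Suzuki coupling. The partners are a ring A vinyl carbinol and a (Z)-iodoalkene that carries the C7 carbinol, the dithiane-masked C8 ketone and the Roche-ester C17/C19 unit.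
- Ring A comes from (S)-carvone: isopropenyl to C14–O (Criegee), quaternary C1 by formylation/methylation, C2 by chelation-controlled acetylide addition, and C9 relayed to C10 by oxirane, Wharton transposition and Wittig–Still rearrangement.

Key step: step 23

Remark: briarane numbering is used (C1 quaternary, C10 the other ring-fusion carbon, C19 the lactone carbonyl); the C2 and C14 oxygens pass through the key step as an acetonide, because the C9 installation needs strong bases, and the three acetates are put on afterwards.

**Ring A fragment**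

Step 1
Reactants: 1 (S)-carvone
Product: 2 (S)-carvone oxide, oxirane across C11–C12 trans to the isopropenyl group [(1S,4S,6S)-1-methyl-4-(prop-1-en-2-yl)-7-oxabicyclo[4.1.0]heptan-2-one]
Conditions: 30% H2O2, NaOH (aq.), MeOH, 0 °C
Reagents that add atoms: hydrogen peroxide, OO
Why: Weitz–Scheffer nucleophilic epoxidation; hydroperoxide adds axially to the enone β-carbon (C12) anti to the C14 isopropenyl group, which places the oxirane on the face that later delivers C9.

Step 2
Reactants: 2 (S)-carvone oxide
Product: 3 hydroxymethylene derivative of 2 at the CH2 next to the ketone (future C1), enol form of the β-keto aldehyde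
Conditions: NaH, HCO2Et, THF (cat. EtOH), 0 °C → rt; then 1 M HCl
Reagents that add atoms: ethyl formate, CCOC=O
Why: crossed Claisen formylation at the only enolizable position, driven by formation of the stabilized β-keto aldehyde enolate.

Step 3
Reactants: 3 hydroxymethylene epoxy ketone
Product: 4 epoxy keto aldehyde with quaternary C1 (methyl trans, formyl cis to the isopropenyl group)
Conditions: MeI, K2CO3, acetone, reflux
Reagents that add atoms: iodomethane, CI
Why: C-alkylation of the β-keto aldehyde enolate; iodomethane approaches the planar enolate carbon anti to the adjacent isopropenyl group and so sets C1.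

Step 4
Reactants: 4 epoxy keto aldehyde
Product: 5 propargylic alcohol, 4 with the formyl group converted into an (R)-1-hydroxyprop-2-ynyl group (C2 carbinol)
Conditions: HC≡CMgBr (0.5 M in THF), CH2Cl2, −78 °C; aq. NH4Cl
Reagents that add atoms: ethynylmagnesium bromide, C#C[Mg]Br
Why: chelation-controlled Grignard addition: magnesium bridges the formyl and C10 keto oxygens and the acetylide attacks the aldehyde from the side of the C1 methyl group, away from C14 and its isopropenyl group, which sets C2, while the doubly flanked ketone does not react at −78 °C.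

Step 5
Reactants: 5 propargylic alcohol
Product: 8 epoxy ketone diacetate (C14 acetate in place of the isopropenyl group; C2 acetate; ethynyl group kept), via methoxy hydroperoxide 6 (not isolated), via peroxy acetate 7 (not isolated)
Conditions: O3, CH2Cl2/MeOH, −78 °C; then Ac2O, Et3N, 4-(dimethylamino)pyridine (DMAP), CH2Cl2, 0 → 40 °C
Reagents that add atoms: ozone, [O-][O+]=O; methanol, CO; acetic anhydride, CC(=O)OC(C)=O
Why: ozonolysis of the 1,1-disubstituted alkene in methanol (the alkyne reacts far more slowly) followed by Criegee rearrangement of the peroxy acetate, in which C14 migrates to oxygen with retention; the free C2 hydroxyl is acetylated in the same pot.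

Step 6
Reactants: 8 epoxy ketone diacetate (ethynyl)
Product: 9 epoxy ketone diacetate (vinyl)
Conditions: H2 (1 atm), Pd/CaCO3 poisoned with Pb(OAc)2, quinoline, EtOAc, rt
Reagents that add atoms: none
Why: Lindlar semihydrogenation of the terminal alkyne to the vinyl group needed for the later hydroboration; the alkyne was only needed to survive the ozonolysis.

Step 7
Reactants: 9 epoxy ketone diacetate (vinyl)
Product: 11 triol (free C2/C12/C14 hydroxyls; C10=C11 alkene), via Wharton allylic alcohol 10 (not isolated)
Conditions: N2H4·H2O, AcOH (cat.), MeOH, 0 °C → rt, argon; then K2CO3, MeOH, rt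
Reagents that add atoms: none
Why: Wharton transposition (hydrazone, oxirane opening, loss of N2) converts the α,β-epoxy ketone into the C12 allylic alcohol with the oxirane C12–O bond and its configuration kept, and methanolysis then removes both acetates.

Step 8
Reactants: 11 triol
Product: 12 acetonide of the C2/C14 diol, C12 hydroxyl free
Conditions: 2,2-dimethoxypropane, pyridinium p-toluenesulfonate, CH2Cl2, rt
Reagents that add atoms: 2,2-dimethoxypropane, COC(C)(C)OC
Why: thermodynamically controlled ketalization; only the C2/C14 1,3-diol can close a six-membered dioxane (the C12 and C14 hydroxyls are trans on the ring), so the allylic C12 hydroxyl stays free.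

Step 9
Reactants: 12 acetonide allylic alcohol
Product: 13 (tributylstannyl)methyl ether of the C12 hydroxyl
Conditions: KH, 18-crown-6, THF, 0 °C; Bu3SnCH2I, rt
Reagents that add atoms: (iodomethyl)tributylstannane, CCCC[Sn](CCCC)(CCCC)CI
Why: Williamson etherification of the potassium alkoxide with the reactive primary iodide (Still reagent).

Step 10
Reactants: 13 stannylmethyl ether
Product: 15 ring A alcohol (C9 hydroxymethyl on C10 cis to the C1 methyl; C11=C12 alkene; C2/C14 acetonide; vinyl on C2), via alkoxymethyllithium 14 (not isolated)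
Conditions: n-BuLi, THF, −78 °C; aq. NH4Cl
Reagents that add atoms: none
Why: Wittig–Still [2,3]-sigmatropic rearrangement after tin–lithium exchange; the CH2O unit passes suprafacially from the C12 oxygen to C10, so C9 arrives on the face of the former oxirane (cis to the C1 methyl, trans to the C2 chain) and the alkene moves to C11=C12.

**Iodoalkene fragment**

Step 11
Reactants: 16 methyl (S)-3-hydroxy-2-methylpropanoate (Roche ester)
Product: 17 methyl (S)-3-(tert-butyldimethylsilyloxy)-2-methylpropanoate
Conditions: TBSCl, imidazole, DMF, rt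
Reagents that add atoms: tert-butyldimethylsilyl chloride, CC(C)(C)[Si](C)(C)Cl
Why: standard silylation of the primary alcohol (future C19 oxygen).

Step 12
Reactants: 17 silyl ether ester
Product: 18 (S)-3-(tert-butyldimethylsilyloxy)-2-methylpropanal
Conditions: i-Bu2AlH, CH2Cl2, −78 °C; aq. potassium sodium tartrate
Reagents that add atoms: none
Why: partial reduction of the ester with i-Bu2AlH at low temperature, where the tetrahedral aluminium acetal survives until work-up; the aldehyde (future C8) is used crude to avoid epimerization at C17.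

Step 13
Reactants: 18 aldehyde
Product: 19 2-[(2S)-1-(tert-butyldimethylsilyloxy)propan-2-yl]-1,3-dithiane
Conditions: HS(CH2)3SH, BF3·OEt2 (substoichiometric), CH2Cl2, −78 → −30 °C
Reagents that add atoms: propane-1,3-dithiol, SCCCS
Why: Lewis-acid thioacetalization at low temperature, which masks C8 as an acyl-anion equivalent without epimerizing C17.

Step 14
Reactants: 20 but-2-yn-1-ol
Product: 21 but-2-ynal (used as a CH2Cl2/THF solution)
Conditions: MnO2, CH2Cl2, rt; filtration
Reagents that add atoms: none
Why: selective MnO2 oxidation of a propargylic alcohol to the ynal.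

Step 15
Reactants: 19 dithiane; 21 but-2-ynal
Product: 23 propargylic alcohol (dithiane adduct of but-2-ynal; C7 epimer mixture), via lithiated dithiane 22 (not isolated)
Conditions: n-BuLi, THF, −20 °C; then 21, −78 °C; aq. NH4Cl
Reagents that add atoms: none
Why: Corey–Seebach umpolung; the 2-lithio-1,3-dithiane adds 1,2 to the ynal in THF without HMPA and forms C7–C8, and the C7 configuration does not matter because it is erased in the next step.

Step 16
Reactants: 23 propargylic alcohol mixture
Product: 24 ynone (C7 ketone between the propynyl group and the dithiane carbon)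
Conditions: Dess–Martin periodinane, NaHCO3, CH2Cl2, 0 °C → rt
Reagents that add atoms: none
Why: Dess–Martin oxidation of the secondary propargylic alcohol; in dry CH2Cl2 the dithiane is not cleaved.

Step 17
Reactants: 24 ynone
Product: 25 (S)-propargylic alcohol (C7)
Conditions: (R)-tetrahydro-1-methyl-3,3-diphenyl-1H,3H-pyrrolo[1,2-c][1,3,2]oxazaborole ((R)-Me-CBS), BH3·SMe2, THF, −30 °C
Reagents that add atoms: none
Why: Corey–Bakshi–Shibata reduction under reagent control; the quaternary dithianyl carbon is the large group and the propynyl group the small one, so the (R)-catalyst delivers hydride to the face that gives the (S)-carbinol.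

Step 18
Reactants: 25 (S)-propargylic alcohol
Product: 27 (Z)-iodoalkene alcohol (iodine on C5 cis to C7), via cyclic vinylalanate 26 (not isolated)
Conditions: NaAlH2(OCH2CH2OMe)2 (toluene solution), THF, 0 °C → rt; EtOAc; then I2, THF, −78 → 0 °C
Reagents that add atoms: iodine, II
Why: hydroxyl-directed trans-hydroalumination puts hydride on C6 and aluminium on C5 within a five-membered alanate, and iodinolysis with retention gives the (Z)-3-iodoallylic alcohol.

Step 19
Reactants: 27 iodoalkene alcohol
Product: 28 bis-silyl iodoalkene (C7 OTBS, C19 OTBS, C8 dithiane)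
Conditions: TBSOTf, 2,6-lutidine, CH2Cl2, −78 → 0 °C
Reagents that add atoms: tert-butyldimethylsilyl triflate, CC(C)(C)[Si](C)(C)OS(=O)(=O)C(F)(F)F
Why: silylation of the hindered secondary allylic alcohol with the reactive silyl triflate.

**Fragment union and endgame**

Step 20
Reactants: 15 ring A alcohol; 28 iodoalkene
Product: 30 coupled seco alcohol (C4–C5 bond formed; Z alkene at C5=C6; C8 dithiane), via alkylborane 29 (not isolated)
Conditions: 9-BBN (2.5 equiv), THF, rt; then 28, PdCl2(dppf) [dppf = 1,1′-bis(diphenylphosphino)ferrocene], AsPh3, Cs2CO3, DMF/H2O, rt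
Reagents that add atoms: none
Why: B-alkyl Suzuki–Miyaura coupling: anti-Markovnikov hydroboration of the vinyl group gives the C4 borane (the free C9 hydroxyl is held as its borinate), and zerovalent palladium couples it with the alkenyl iodide with retention of the alkene geometry.

Step 21
Reactants: 30 coupled dithiane
Product: 31 hydroxy ketone (C8 ketone, C9 primary alcohol)
Conditions: MeI, CaCO3, MeCN/H2O 9:1, 45 °C
Reagents that add atoms: water, O
Why: alkylative dithiane hydrolysis under buffered, non-oxidizing conditions that leave the alkenes, silyl ethers, acetonide and the C17 stereocentre next to the new ketone untouched.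

Step 22
Reactants: 31 hydroxy ketone
Product: 32 seco keto aldehyde (C9 aldehyde on ring A, C8 ketone), used at once
Conditions: Dess–Martin periodinane, NaHCO3, CH2Cl2, 0 °C
Reagents that add atoms: none
Why: buffered Dess–Martin oxidation gives the β,γ-unsaturated aldehyde (α-cyclocitral type) without base, so C10 is neither epimerized nor brought into conjugation.

Step 23
Reactants: 32 seco keto aldehyde
Product: 33 ten-membered cis C8/C9 diol (C8 tertiary OH, C9 secondary OH; C7 and C19 OTBS; C2/C14 acetonide)
Conditions: SmI2 (0.1 M in THF, 4 equiv), THF, −78 °C → rt, slow addition of 32 (final concentration about 2 mM); aq. NH4Cl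
Reagents that add atoms: none
Why: Divalent samarium reduces the more easily reduced C9 aldehyde to a ketyl, whose carbon adds to the C8 ketone carbonyl bound to the same, now trivalent, samarium, and a second electron gives the samarium diolate that is protonated on work-up; the closest known reaction type is the SmI2 pinacol cyclization of keto aldehydes, which is known for medium and large rings. The ten-membered ring closes by attack of the C9 ketyl radical on the C8 carbonyl carbon with the C=O bond outside the new ring (10-exo-trig). C9 is set by the C10 stereocentre, the new bond forming anti to the quaternary C1 with the ring A alkene carbon C11 next to the ketyl oxygen. C8 is set by the C7 silyloxy group in the polar Felkin–Anh sense, the bulky non-chelating OTBS lying anti to the incoming carbon and H-7 toward it. Both preferences lead to the diastereomer in which one trivalent samarium can bridge the two oxygens, which is the cis diol. The step needs aldehyde-first reduction and survival of the α-silyloxy ketone, which working without HMPA at low temperature should secure, and ring closure over oligomerization, which high dilution secures; acetonide and silyl ethers are inert to SmI2.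

Step 24
Reactants: 33 cis diol
Product: 34 C9 acetate
Conditions: Ac2O, pyridine, DMAP (cat.), CH2Cl2, rt
Reagents that add atoms: acetic anhydride, CC(=O)OC(C)=O
Why: acylation of the only free secondary hydroxyl (the tertiary C8 hydroxyl is inert), done before desilylation so that C19 can later form a lactol only with the C7 hydroxyl.

Step 25
Reactants: 34 C9 acetate
Product: 35 pentaol monoacetate (free C2, C7, C8, C14 and C19 hydroxyls, C9 acetate)
Conditions: 48% aq. HF, MeCN, 0 °C → rt
Reagents that add atoms: none
Why: acidic fluoride cleaves both TBS ethers and hydrolyses the 1,3-dioxane acetonide in one operation while the acetate is kept.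

Step 26
Reactants: 35 pentaol monoacetate
Product: 37 γ-lactone triol (lactone C7–O–C19(=O); free C2/C8/C14 hydroxyls), via lactol 36 (not isolated)
Conditions: 2,2,6,6-tetramethylpiperidin-1-oxyl (TEMPO, cat.), PhI(OAc)2, CH2Cl2, rt
Reagents that add atoms: none
Why: TEMPO/PhI(OAc)2 oxidative lactonization: the primary C19 alcohol is oxidized first, the aldehyde is trapped by the C7 hydroxyl as the five-membered lactol, and the lactol is oxidized on to the lactone, while the secondary C2, C7 and C14 hydroxyls, each next to a fully substituted carbon, are oxidized much more slowly by the bulky oxoammonium species.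

Step 27
Reactants: 37 γ-lactone triol
Product: 38 target
Conditions: Ac2O, pyridine, DMAP (cat.), CH2Cl2, rt
Reagents that add atoms: acetic anhydride, CC(=O)OC(C)=O
Why: acetylation of the secondary C2 and C14 hydroxyls; the tertiary C8 hydroxyl, flanked by C7, C9 and C17, is not acylated at room temperature.

**Compound list**

1 | (S)-carvone | CC1=CC[C@@H](CC1=O)C(C)=C | starting material
2 | (S)-carvone oxide (oxirane trans to isopropenyl) | C[C@]12O[C@H]1C[C@H](C(C)=C)CC2=O | intermediate
3 | hydroxymethylene epoxy ketone (enol) | C[C@]12O[C@H]1C[C@H](C(C)=C)/C(=C/O)C2=O | intermediate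
4 | epoxy keto aldehyde, quaternary C1 | C[C@]12O[C@H]1C[C@H](C(C)=C)[C@](C)(C=O)C2=O | intermediate
5 | C2 propargylic alcohol | C[C@]12O[C@H]1C[C@H](C(C)=C)[C@](C)([C@H](O)C#C)C2=O | intermediate
6 | methoxy hydroperoxide (not isolated) | C[C@]12O[C@H]1C[C@H](C(C)(OC)OO)[C@](C)([C@H](O)C#C)C2=O | intermediate
7 | peroxy acetate (not isolated) | C[C@]12O[C@H]1C[C@H](C(C)(OC)OOC(C)=O)[C@](C)([C@H](OC(C)=O)C#C)C2=O | intermediate
8 | epoxy ketone diacetate, ethynyl | C[C@]12O[C@H]1C[C@H](OC(C)=O)[C@](C)([C@H](OC(C)=O)C#C)C2=O | intermediate
9 | epoxy ketone diacetate, vinyl | C[C@]12O[C@H]1C[C@H](OC(C)=O)[C@](C)([C@H](OC(C)=O)C=C)C2=O | intermediate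
10 | Wharton allylic alcohol diacetate (not isolated) | CC1=C[C@@](C)([C@H](OC(C)=O)C=C)[C@@H](OC(C)=O)C[C@@H]1O | intermediate
11 | triol (C2, C12, C14 hydroxyls) | CC1=C[C@@](C)([C@H](O)C=C)[C@@H](O)C[C@@H]1O | intermediate
12 | C2/C14 acetonide, C12 alcohol | CC1=C[C@@]2(C)[C@@H](C=C)OC(C)(C)O[C@H]2C[C@@H]1O | intermediate
13 | C12 (tributylstannyl)methyl ether | CC1=C[C@@]2(C)[C@@H](C=C)OC(C)(C)O[C@H]2C[C@@H]1OC[Sn](CCCC)(CCCC)CCCC | intermediate
14 | alkoxymethyllithium (not isolated) | CC1=C[C@@]2(C)[C@@H](C=C)OC(C)(C)O[C@H]2C[C@@H]1OC[Li] | intermediate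
15 | ring A alcohol (C9 hydroxymethyl on C10) | OC[C@H]1C(C)=CC[C@@H]2OC(C)(C)O[C@H](C=C)[C@]12C | intermediate
16 | methyl (S)-3-hydroxy-2-methylpropanoate | COC(=O)[C@@H](C)CO | starting material
17 | methyl (S)-3-(tert-butyldimethylsilyloxy)-2-methylpropanoate | COC(=O)[C@@H](C)CO[Si](C)(C)C(C)(C)C | intermediate
18 | (S)-3-(tert-butyldimethylsilyloxy)-2-methylpropanal | O=C[C@@H](C)CO[Si](C)(C)C(C)(C)C | intermediate
19 | 2-[(2S)-1-(tert-butyldimethylsilyloxy)propan-2-yl]-1,3-dithiane | C[C@@H](CO[Si](C)(C)C(C)(C)C)C1SCCCS1 | intermediate
20 | but-2-yn-1-ol | CC#CCO | starting material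
21 | but-2-ynal | CC#CC=O | intermediate
22 | 2-lithio dithiane (not isolated) | C[C@@H](CO[Si](C)(C)C(C)(C)C)C1([Li])SCCCS1 | intermediate
23 | propargylic alcohol, C7 epimers | CC#CC(O)C1(SCCCS1)[C@@H](C)CO[Si](C)(C)C(C)(C)C | intermediate
24 | ynone | CC#CC(=O)C1(SCCCS1)[C@@H](C)CO[Si](C)(C)C(C)(C)C | intermediate
25 | (S)-propargylic alcohol | CC#C[C@H](O)C1(SCCCS1)[C@@H](C)CO[Si](C)(C)C(C)(C)C | intermediate
26 | cyclic vinylalanate, sodium salt (not isolated) | CC1=C[C@@H](C2(SCCCS2)[C@@H](C)CO[Si](C)(C)C(C)(C)C)O[Al-]1(OCCOC)OCCOC.[Na+] | intermediate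
27 | (Z)-iodoalkene alcohol | C/C(I)=C/[C@H](O)C1(SCCCS1)[C@@H](C)CO[Si](C)(C)C(C)(C)C | intermediate
28 | bis-silyl (Z)-iodoalkene | C/C(I)=C/[C@H](O[Si](C)(C)C(C)(C)C)C1(SCCCS1)[C@@H](C)CO[Si](C)(C)C(C)(C)C | intermediate
29 | alkylborane (C4 borane and C9 borinate of 9-BBN; not isolated) | C1CCC2CCCC1B2OC[C@H]1C(C)=CC[C@@H]2OC(C)(C)O[C@H](CCB3C4CCCC3CCC4)[C@]12C | intermediate
30 | coupled seco alcohol, C8 dithiane | OC[C@H]1C(C)=CC[C@@H]2OC(C)(C)O[C@H](CC/C(C)=C\[C@H](O[Si](C)(C)C(C)(C)C)C3(SCCCS3)[C@@H](C)CO[Si](C)(C)C(C)(C)C)[C@]12C | intermediate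
31 | hydroxy ketone | OC[C@H]1C(C)=CC[C@@H]2OC(C)(C)O[C@H](CC/C(C)=C\[C@H](O[Si](C)(C)C(C)(C)C)C(=O)[C@@H](C)CO[Si](C)(C)C(C)(C)C)[C@]12C | intermediate
32 | seco keto aldehyde (key-step precursor) | O=C[C@H]1C(C)=CC[C@@H]2OC(C)(C)O[C@H](CC/C(C)=C\[C@H](O[Si](C)(C)C(C)(C)C)C(=O)[C@@H](C)CO[Si](C)(C)C(C)(C)C)[C@]12C | intermediate
33 | ten-membered cis C8/C9 diol (key-step product) | CC1(C)O[C@H]2CC=C(C)[C@@H]3[C@@H](O)[C@](O)([C@@H](C)CO[Si](C)(C)C(C)(C)C)[C@@H](O[Si](C)(C)C(C)(C)C)/C=C(/C)CC[C@@H](O1)[C@@]23C | intermediate
34 | C9 acetate | CC1(C)O[C@H]2CC=C(C)[C@@H]3[C@@H](OC(C)=O)[C@](O)([C@@H](C)CO[Si](C)(C)C(C)(C)C)[C@@H](O[Si](C)(C)C(C)(C)C)/C=C(/C)CC[C@@H](O1)[C@@]23C | intermediate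
35 | pentaol monoacetate | O[C@H]1CC=C(C)[C@@H]2[C@@H](OC(C)=O)[C@](O)([C@@H](C)CO)[C@@H](O)/C=C(/C)CC[C@@H](O)[C@@]12C | intermediate
36 | lactol (not isolated) | O[C@H]1CC=C(C)[C@@H]2[C@@H](OC(C)=O)[C@@]3(O)[C@H](/C=C(/C)CC[C@@H](O)[C@@]12C)OC(O)[C@@H]3C | intermediate
37 | γ-lactone triol (C2, C8, C14 hydroxyls free) | O[C@H]1CC=C(C)[C@@H]2[C@@H](OC(C)=O)[C@@]3(O)[C@H](/C=C(/C)CC[C@@H](O)[C@@]12C)OC(=O)[C@@H]3C | intermediate
38 | target | CC(=O)O[C@H]1CC=C(C)[C@@H]2[C@@H](OC(C)=O)[C@@]3(O)[C@H](/C=C(/C)CC[C@@H](OC(C)=O)[C@@]12C)OC(=O)[C@@H]3C | target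

**Step count**

Total: 27 steps. Longest linear sequence: 18 steps (steps 1–10, then 20–27); the iodoalkene branch is 9 steps (11–19).

**Steps most likely to fail**

Step 23 (samarium pinacol closure). The ketyl may add to the wrong face at C9, because strain in the ten-membered transition state can override the acyclic Felkin preference, and the trans diol would result. The fallback sets out from 32 and comes back at 33. The closure is run as described and the C9-epimeric diol F1 is oxidized at its secondary hydroxyl with Dess–Martin periodinane (the tertiary C8 hydroxyl cannot react) to the α-hydroxy ketone F2. F2 is reduced with Zn(BH4)2 in Et2O at −20 °C; zinc chelates the C8 hydroxyl and the C9 carbonyl, and hydride should enter from the open periphery of the macrocycle to give the cis diol 33. C9 is then set by hydride addition to a ring ketone and no longer during the C–C bond formation.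

Step 7 (Wharton transposition). Hydrazone formation at the C10 carbonyl, flanked by the quaternary C1 and the fully substituted oxirane carbon C11, may be so slow that hydrazinolysis of the acetates and retro-aldol-type decomposition outrun the transposition. The fallback sets out from 9 and comes back at 10, which is methanolysed to 11 as in the second stage of step 7. NaBH4 in MeOH at 0 °C reduces the ketone to the epoxy alcohol F3 (either C10 epimer serves). PhOC(S)Cl, pyridine and DMAP give the phenyl thionocarbonate F4. Bu3SnH and azobisisobutyronitrile in toluene at 80 °C generate the C10 radical, which opens the oxirane (Barton-type radical fragmentation of an α,β-epoxy thionocarbonate) to the C12 alkoxy radical and, after hydrogen transfer, to the allylic alcohol diacetate 10.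

Step 4 (acetylide addition). Addition through a non-chelated, dipole-opposed conformer would erode or invert the facial selectivity at C2. The fallback sets out from 5 (as the C2 epimer mixture) and comes back at 5. Dess–Martin periodinane oxidizes the epimers to the ynone F5. Reduction with (S)-tetrahydro-1-methyl-3,3-diphenyl-1H,3H-pyrrolo[1,2-c][1,3,2]oxazaborole and BH3·SMe2 in THF at −30 °C then sets C2 under reagent control (quaternary C1 as the large group, ethynyl as the small one), while the doubly flanked C10 ketone should react much more slowly.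

Further compounds
F1 | step 23 | C9-epimeric (trans) diol | CC1(C)O[C@H]2CC=C(C)[C@@H]3[C@H](O)[C@](O)([C@@H](C)CO[Si](C)(C)C(C)(C)C)[C@@H](O[Si](C)(C)C(C)(C)C)/C=C(/C)CC[C@@H](O1)[C@@]23C
F2 | step 23 | α-hydroxy ketone (C9 ketone, C8 tertiary alcohol) | CC1(C)O[C@H]2CC=C(C)[C@@H]3C(=O)[C@](O)([C@@H](C)CO[Si](C)(C)C(C)(C)C)[C@@H](O[Si](C)(C)C(C)(C)C)/C=C(/C)CC[C@@H](O1)[C@@]23C
F3 | step 7 | epoxy alcohol (C10 carbinol, either epimer) | C[C@]12O[C@H]1C[C@H](OC(C)=O)[C@](C)([C@H](OC(C)=O)C=C)C2O
F4 | step 7 | phenyl thionocarbonate of the epoxy alcohol | C[C@]12O[C@H]1C[C@H](OC(C)=O)[C@](C)([C@H](OC(C)=O)C=C)C2OC(=S)Oc1ccccc1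
F5 | step 4 | ynone (C2 ketone) | C[C@]12O[C@H]1C[C@H](C(C)=C)[C@](C)(C(=O)C#C)C2=O
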